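| flask | left-handed substrate | right-handed substrate | coupling partner | temperature | remark | time |
|---|---|---|---|---|---|---|
| spring | 0.020 M | 0.020 M | 3 equiv | 100 °C | the very flask that is asked about, followed so far |  |
| autumn | 0.020 M | 0.020 M | 3 equiv | 106 °C | run made earlier |  |
| flask | 0.020 M | 0.020 M | 3.00 equiv | 100 °C |  | 8.0 d |

| run | time / d | left-handed product / % | left-handed substrate / % |
|---|---|---|---|
| spring | 0.500 | 18 | 33 |
| spring | 1.04 | 23 | 31 |
| spring | 1.67 | 29 | 28 |
| spring | 3.00 | 31 | 23 |
| spring | 6.00 | 35 | 24 |
| autumn | 0.500 | 24 | 32 |
| autumn | 1.04 | 29 | 28 |
| autumn | 1.67 | 31 | 25 |
| autumn | 3.00 | 39 | 24 |
| autumn | 6.00 | 36 | 22 |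

(each reading ± 1.5 percentage points)

- coupling partner is single-handed; left-handed substrate and right-handed substrate are mirror images of each other, charged as a racemate, each of them at the stated concentration
- left-handed product that was removed still counts
- what was read earlier has a scatter of 1.5 percentage points, one standard deviation
- additions bring no volume worth counting
- the handed part of coupling partner does not stay in what it makes, so the products of the two hands are mirror images too

- red: at 8.0 d take out 90 % of the left-handed product then present, then wait 2.5 d
- teal: change nothing and wait 2.5 d more
- grey: at 8.0 d raise the temperature by 10 K, then wait 2.5 d
- blue: at 8.0 d add coupling partner, 100 % of the amount charged, then wait 2.5 d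

- left-handed product, in percent of the left-handed substrate and right-handed substrate together first charged, at 8.0 d
- what to do for the largest gain in left-handed product; "none" if nothing gains more than 2 percentage points (red / teal / grey / blue / none)
- left-handed product present, with what was taken out counted in, in percent of the left-handed substrate and right-handed substrate together first charged, after red
- left-handed product present, with what was taken out counted in, in percent of the left-handed substrate and right-handed substrate together first charged, after blue

- The spring run, which is this very flask followed so far, stands at 6.00 d with 35 % left-handed product and 24 % left-handed substrate. Together these exceed the left-handed part of the charge, so you can conclude that the substrate hands turn into each other.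
- Take the two substrates as level. What has coupled is then the charge minus twice the left-handed substrate, 52.0 %, and this lets you get at the right-handed product, which nobody read.
- Now divide the rate of making left-handed product by the rate of making both products, so that time drops out. The reading gives 0.673, and that number is f, the left share: left-handed product made per unit of both products made. Its usual relative is the selectivity factor, here 2.06.
- Left-handed substrate stays between 23 % and 24 % from 3.00 d on, which is within the scatter. Yet only 1.04 equivalents have coupled, fewer than the 3.00 equiv of coupling partner charged. You may therefore judge, without proof, that coupling partner is lost by another path.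
- A fresh charge should then repeat the first one. The substrates stand at 48.0 % of the charge, and another such share of them survives, so blue gains f times the substrate consumed, 17 percentage points. Added to the last reading, this gives 51.8 %.
- The weak link is that the fresh charge gets 2.5 d, not 6.00 d. The substrates stood at 56.0 % at 1.67 d and 46.0 % at 3.00 d, so taking the higher survival of the two, which means the smaller share consumed, gives 14 points. Your range for blue is 49.0 % to 51.8 %, and you expect the other options to stay under 2 points.
- The forecast gives 36 % now, blue as best, 36.5 % after red and 50 % after blue, holding that “Fresh partner restarts the reaction”. Its blue value is lower than your upper figure but inside your range.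
- The flask gives 34.5 % now, 34.8 % after red and 50.9 % after blue. The best option is blue, with a gain of 16 points against 0.37 points for grey.

    2 coupling partner → self-condensation product (k = 0.0190 L mol⁻¹ min⁻¹, Ea = 70.0 kJ mol⁻¹)
    left-handed substrate ⇌ right-handed substrate (k = 0.00350 min⁻¹, Ea = 114 kJ mol⁻¹)
    coupling partner + right-handed substrate → right-handed product (k = 0.00940 L mol⁻¹ min⁻¹, Ea = 74.0 kJ mol⁻¹)
    coupling partner + left-handed substrate → left-handed product (k = 0.0190 L mol⁻¹ min⁻¹, Ea = 100 kJ mol⁻¹)
    (constants at 100 °C)

- At 8.00 d this flask holds 34.5 % left-handed product and 17.5 % right-handed product, a left share of 0.663, while 0.399 % of its coupling partner is still free and 0.0195 M of self-condensation product stands. Now carry f to the neighbour flask, charged with 1.80 equiv of coupling partner, where left-handed substrate ends at 29.1 %. The reckoning gives f times the coupled share, 28.1 % of left-handed product, and that flask holds 27.8 %.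

Readings and results stem from a simulated flask for substances that don't exist; noise was put on by code.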